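**Plan**

- Numbering (thymol type): C7 is the benzylic CH2O carbon on the ring, C8 the quaternary oxirane carbon, C9 the oxirane CH2, C10 the acyloxymethyl carbon on C8.
- Cuts, in order: the phenolic tiglate C–O bond; C8–C9 and C9–O of the oxirane; the C10–O ester bond; the aryl–C8 bond; the C7–O ester bond.
- Enabling feature: the ring C8–C9–O is a terminal 2,2-disubstituted oxirane whose C8 already holds the arene and C10, so removing the methylene C9 leaves an aryl ketone at C8 whose carbonyl oxygen is the oxirane oxygen.
- Forward: the arene of methyl 4-bromo-3-hydroxybenzoate is silylated, reduced and acylated at C7; the C8–C10 unit is joined by Stille coupling, C10 is brominated and esterified; the oxirane, the only ring formed, closes in step 6; desilylation and tigloylation finish.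
- Stereochemistry: C8 is the sole stereocentre, set in step 6 by the chiral LaLi3(binaphthoxide)3 catalyst (C9 delivered to the Re face, R configuration); the E olefin enters intact with tigloyl chloride.

Key step: step 6

Assumption: the sense of induction is taken from the aryl methyl ketone series with the acyloxymethyl group in the place of methyl; the (R)-binaphthol complex is written on the premise that it is the antipode that turns acetophenone into (R)-2-methyl-2-phenyloxirane, and the (S)-binaphthol complex takes its place if the premise or the analogy fails.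

**Route**

Step 1
Reactants: 1 methyl 4-bromo-3-hydroxybenzoate
Product: 2 methyl 4-bromo-3-(triisopropylsilyloxy)benzoate
Conditions: iPr3SiCl, imidazole, DMF, rt
Reagents that add atoms: triisopropylsilyl chloride, CC(C)[Si](Cl)(C(C)C)C(C)C
Why: Imidazole-promoted O-silylation of the only protic group gives a bulky aryl silyl ether that should withstand the hydride, palladium, bromination and ylide steps and still fall to fluoride.

Step 2
Reactants: 2 methyl 4-bromo-3-(triisopropylsilyloxy)benzoate
Product: 3 [4-bromo-3-(triisopropylsilyloxy)phenyl]methanol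
Conditions: iBu2AlH (2.5 equiv), CH2Cl2, −78 to 0 °C; aq. potassium sodium tartrate
Reagents that add atoms: none
Why: Hydride reduction of the methyl ester to the primary alcohol with iBu2AlH at low temperature should leave the aryl bromide and the aryl silyl ether untouched.

Step 3
Reactants: 3 [4-bromo-3-(triisopropylsilyloxy)phenyl]methanol; 4 isobutyryl chloride
Product: 5 4-bromo-3-(triisopropylsilyloxy)benzyl isobutyrate
Conditions: Et3N, DMAP (cat.), CH2Cl2, 0 °C to rt
Reagents that add atoms: none
Why: DMAP-catalysed O-acylation of the primary benzylic alcohol with the acid chloride installs the C7 isobutyrate, which is inert to the neutral coupling, bromination and carboxylate conditions that follow.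

Step 4
Reactants: 5 4-bromo-3-(triisopropylsilyloxy)benzyl isobutyrate; 6 tributyl(1-ethoxyvinyl)stannane
Product: 8 4-(2-bromoacetyl)-3-(triisopropylsilyloxy)benzyl isobutyrate, via 1-ethoxyvinyl arene 7 (not isolated)
Conditions: PdCl2(PPh3)2 (5 mol%), toluene, 100 °C; then NBS, THF/H2O, 0 °C
Reagents that add atoms: N-bromosuccinimide, O=C1CCC(=O)N1Br; water, O
Why: Migita–Kosugi–Stille coupling forms the aryl–C8 bond under neutral conditions that spare ester and silyl ether, and electrophilic bromination of the electron-rich enol ether in wet THF, far faster than ring bromination, gives a hemiketal that collapses to the bromomethyl ketone.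

Step 5
Reactants: 8 4-(2-bromoacetyl)-3-(triisopropylsilyloxy)benzyl isobutyrate; 9 isobutyric acid
Product: 10 2-[4-(isobutyryloxymethyl)-2-(triisopropylsilyloxy)phenyl]-2-oxoethyl isobutyrate
Conditions: iPr2NEt, MeCN, rt
Reagents that add atoms: none
Why: SN2 displacement of the carbonyl-activated bromide at C10 by the ammonium carboxylate (phenacyl ester formation) is fast at room temperature, and the hindered, weakly nucleophilic base should neither quaternise nor cleave the aryl silyl ether.

Step 6
Reactants: 10 2-[4-(isobutyryloxymethyl)-2-(triisopropylsilyloxy)phenyl]-2-oxoethyl isobutyrate; 11 trimethylsulfoxonium iodide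
Product: 14 [(2R)-2-[4-(isobutyryloxymethyl)-2-(triisopropylsilyloxy)phenyl]oxiran-2-yl]methyl isobutyrate, via dimethyloxosulfonium methylide 12 (not isolated), via sulfoxonium betaine 13 (not isolated)
Conditions: NaH, THF, reflux, filtration (ylide solution); then 10, LaLi3[(R)-binaphthoxide]3 (10 mol%), [2,4,6-(MeO)3C6H2]3P=O (10 mol%), MS 5Å, THF, rt
Reagents that add atoms: none
Why: The trivalent lanthanum centre of the binaphthoxide complex, tuned by the triarylphosphine oxide, activates the C8 carbonyl while a lithium binaphthoxide site holds ylide 12, whose carbon adds to C8 (C8–C9 bond) to give betaine 13; the C8 alkoxide then displaces dimethyl sulfoxide from C9 (C9–O bond), so the oxirane oxygen is the former ketone oxygen. The closest known reaction type is the catalytic asymmetric Corey–Chaykovsky epoxidation of ketones with this ylide under lanthanum–lithium binaphthoxide and phosphine oxide, established chiefly for methyl ketones and applied here to an acyloxymethyl aryl ketone. The single ring, the oxirane C8–C9–O, closes in the 3-exo-tet mode. C8, the only new stereocentre, is controlled by the binaphthoxide framework, which should deliver the methylene to the Re face of the ketone and so give the R configuration. The step needs facial selectivity between the aryl and acyloxymethyl flanks and chemoselectivity for the ketone over the two isobutyrates and over enolisation at C10; the first rests on the large, twisted ortho-triisopropylsilyloxyaryl group set against a primary CH2O group in the place of methyl, the second on the higher electrophilicity of the ketone toward the stabilised, weakly basic ylide at room temperature.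

Step 7
Reactants: 14 [(2R)-2-[4-(isobutyryloxymethyl)-2-(triisopropylsilyloxy)phenyl]oxiran-2-yl]methyl isobutyrate
Product: 15 [(2R)-2-[2-hydroxy-4-(isobutyryloxymethyl)phenyl]oxiran-2-yl]methyl isobutyrate
Conditions: Bu4NF, AcOH (1:1), THF, 0 °C
Reagents that add atoms: none
Why: Fluoride-induced cleavage of the aryl silicon–oxygen bond (desilylation) is much faster than attack on alkyl esters or the oxirane, and the acetic acid buffer should deliver the neutral phenol instead of a phenoxide that could open the neighbouring benzylic epoxide, so C8 is not touched.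

Step 8
Reactants: 15 [(2R)-2-[2-hydroxy-4-(isobutyryloxymethyl)phenyl]oxiran-2-yl]methyl isobutyrate; 16 tigloyl chloride
Product: 17 5-(isobutyryloxymethyl)-2-[(2R)-2-(isobutyryloxymethyl)oxiran-2-yl]phenyl (E)-2-methylbut-2-enoate (CNP0189152.1)
Conditions: pyridine, DMAP (cat.), CH2Cl2, 0 °C
Reagents that add atoms: none
Why: O-Acylation of the phenol through an acylpyridinium (nucleophilic catalysis) needs neither a free phenoxide nor a strong base, so the oxirane and C8 should survive and the E geometry is carried over from the acid chloride without deconjugation.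

**Compound list**

1 | methyl 4-bromo-3-hydroxybenzoate | COC(=O)c1ccc(Br)c(O)c1 | starting material
2 | methyl 4-bromo-3-(triisopropylsilyloxy)benzoate | COC(=O)c1ccc(Br)c(O[Si](C(C)C)(C(C)C)C(C)C)c1 | intermediate
3 | [4-bromo-3-(triisopropylsilyloxy)phenyl]methanol | OCc1ccc(Br)c(O[Si](C(C)C)(C(C)C)C(C)C)c1 | intermediate
4 | isobutyryl chloride | CC(C)C(Cl)=O | starting material
5 | 4-bromo-3-(triisopropylsilyloxy)benzyl isobutyrate | CC(C)C(=O)OCc1ccc(Br)c(O[Si](C(C)C)(C(C)C)C(C)C)c1 | intermediate
6 | tributyl(1-ethoxyvinyl)stannane | CCCC[Sn](CCCC)(CCCC)C(=C)OCC | starting material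
7 | 4-(1-ethoxyvinyl)-3-(triisopropylsilyloxy)benzyl isobutyrate | CCOC(=C)c1ccc(COC(=O)C(C)C)cc1O[Si](C(C)C)(C(C)C)C(C)C | intermediate (not isolated)
8 | 4-(2-bromoacetyl)-3-(triisopropylsilyloxy)benzyl isobutyrate | CC(C)C(=O)OCc1ccc(C(=O)CBr)c(O[Si](C(C)C)(C(C)C)C(C)C)c1 | intermediate
9 | isobutyric acid | CC(C)C(=O)O | starting material
10 | 2-[4-(isobutyryloxymethyl)-2-(triisopropylsilyloxy)phenyl]-2-oxoethyl isobutyrate | CC(C)C(=O)OCC(=O)c1ccc(COC(=O)C(C)C)cc1O[Si](C(C)C)(C(C)C)C(C)C | intermediate
11 | trimethylsulfoxonium iodide | C[S+](C)(C)=O.[I-] | starting material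
12 | dimethyloxosulfonium methylide | [CH2-][S+](C)(C)=O | intermediate (not isolated)
13 | (2S)-1-(dimethyloxosulfonio)-3-(isobutyryloxy)-2-[4-(isobutyryloxymethyl)-2-(triisopropylsilyloxy)phenyl]propan-2-olate (betaine) | CC(C)C(=O)OCc1ccc([C@]([O-])(COC(=O)C(C)C)C[S+](C)(C)=O)c(O[Si](C(C)C)(C(C)C)C(C)C)c1 | intermediate (not isolated)
14 | [(2R)-2-[4-(isobutyryloxymethyl)-2-(triisopropylsilyloxy)phenyl]oxiran-2-yl]methyl isobutyrate | CC(C)C(=O)OCc1ccc([C@]2(COC(=O)C(C)C)CO2)c(O[Si](C(C)C)(C(C)C)C(C)C)c1 | intermediate
15 | [(2R)-2-[2-hydroxy-4-(isobutyryloxymethyl)phenyl]oxiran-2-yl]methyl isobutyrate | CC(C)C(=O)OCc1ccc([C@]2(COC(=O)C(C)C)CO2)c(O)c1 | intermediate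
16 | tigloyl chloride, (E)-2-methylbut-2-enoyl chloride | C/C=C(\C)C(Cl)=O | starting material
17 | 5-(isobutyryloxymethyl)-2-[(2R)-2-(isobutyryloxymethyl)oxiran-2-yl]phenyl (E)-2-methylbut-2-enoate | C/C=C(\C)C(=O)Oc1cc(COC(=O)C(C)C)ccc1[C@]1(COC(=O)C(C)C)CO1 | target

**Step count and risks**

Total step count: 8. Longest linear sequence: 8 steps, from 1 to 17.

Steps most likely to fail:

Step 6. The catalyst may discriminate poorly between the faces of a ketone flanked by an aryl and an acyloxymethyl group, or the betaine alkoxide may take up the C10 acyl group before ring closure. The fallback gives up the ylide transfer and reaches the same oxirane by epoxidation of an alkene. It sets out from 5, which is coupled under the palladium conditions of step 4 with 2-(tributylstannyl)prop-2-en-1-ol to give 4-(3-hydroxyprop-1-en-2-yl)-3-(triisopropylsilyloxy)benzyl isobutyrate F1. Katsuki–Sharpless asymmetric epoxidation (Ti(OiPr)4, L-(+)-diisopropyl tartrate, tBuOOH, MS 4Å, CH2Cl2, −20 °C) should then give 4-[(2S)-2-(hydroxymethyl)oxiran-2-yl]-3-(triisopropylsilyloxy)benzyl isobutyrate F2, this tartrate being the one that leads to (2S)-glycidols. Acylation of the primary alcohol with 4 and pyridine comes back to the route at 14; the descriptor changes from S to R only because the acylated arm then outranks the ring CH2.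

Step 7. The tertiary benzylic oxirane may open once the ortho oxygen is free, through quinone-methide-type ionisation assisted by the phenol or phenoxide, during desilylation or on handling of 15. The fallback avoids a free phenol altogether. It sets out from 14 and comes back at 17: Bu4NF is added slowly to a cold THF solution of 14 and excess tiglic anhydride, so that the phenoxide is acylated as it is released. No new compound is made.

Step 4. Oxidative addition and transmetalation may be slow at the electron-rich bromide flanked by the triisopropylsilyloxy group, with protodestannylation or loss of the enol ether before bromination. The fallback replaces the cross-coupling by acylation of an aryllithium. It sets out from 3, which is silylated (tBuMe2SiCl, imidazole, DMF) to {[4-bromo-3-(triisopropylsilyloxy)benzyl]oxy}(tert-butyl)dimethylsilane F3. Bromine–lithium exchange (nBuLi, THF, kept at −78 °C to suppress silyl migration from oxygen to carbon) and Weinreb ketone synthesis with N-methoxy-N-methyl-2-(tert-butyldimethylsilyloxy)acetamide should give 2-(tert-butyldimethylsilyloxy)-1-[4-(tert-butyldimethylsilyloxymethyl)-2-(triisopropylsilyloxy)phenyl]ethanone F4. Camphorsulfonic acid in MeOH removes both primary silyl ethers, the aryl silyl ether being stable to mild acid, to give 2-hydroxy-1-[4-(hydroxymethyl)-2-(triisopropylsilyloxy)phenyl]ethanone F5. Double acylation with 4 and pyridine comes back to the route at 10.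

Further compounds
F1 | step 6 | 4-(3-hydroxyprop-1-en-2-yl)-3-(triisopropylsilyloxy)benzyl isobutyrate | CC(C)C(=O)OCc1ccc(C(=C)CO)c(O[Si](C(C)C)(C(C)C)C(C)C)c1
F2 | step 6 | 4-[(2S)-2-(hydroxymethyl)oxiran-2-yl]-3-(triisopropylsilyloxy)benzyl isobutyrate | CC(C)C(=O)OCc1ccc([C@]2(CO)CO2)c(O[Si](C(C)C)(C(C)C)C(C)C)c1
F0 | step 7 | none | none
F3 | step 4 | {[4-bromo-3-(triisopropylsilyloxy)benzyl]oxy}(tert-butyl)dimethylsilane | CC(C)[Si](Oc1cc(CO[Si](C)(C)C(C)(C)C)ccc1Br)(C(C)C)C(C)C
F4 | step 4 | 2-(tert-butyldimethylsilyloxy)-1-[4-(tert-butyldimethylsilyloxymethyl)-2-(triisopropylsilyloxy)phenyl]ethanone | CC(C)[Si](Oc1cc(CO[Si](C)(C)C(C)(C)C)ccc1C(=O)CO[Si](C)(C)C(C)(C)C)(C(C)C)C(C)C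
F5 | step 4 | 2-hydroxy-1-[4-(hydroxymethyl)-2-(triisopropylsilyloxy)phenyl]ethanone | CC(C)[Si](Oc1cc(CO)ccc1C(=O)CO)(C(C)C)C(C)C
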